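## Retrosynthetic overview

1. Target 11 ⇒ acyclic chalcone 8 in a single flask operation: ring D (2H-pyran) closes first by aryl propargyl ether Claisen / 1,5-H shift / oxa-6π, then ring C (pyranone) closes by catalytic asymmetric oxa-Michael addition, which sets C2 as (S).
2. Chalcone 8 ⇒ Claisen–Schmidt condensation of ketone 3 (ring A, prenyl already in place) with aldehyde 6 (ring B carrying the masked chromene).
3. 3 ⇒ 2,4-dihydroxyacetophenone + prenyl bromide (C-prenylation); 6 ⇒ 4-hydroxybenzaldehyde + 3-chloro-3-methylbut-1-yne (O-alkylation).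
4. Ring order: A and B are bought; D, then C, are formed in the last step.

Assumption: the stereocentre in the SMILES is (2S), and the epi-quinidine-derived thiourea is assumed to deliver the phenol to the Si face of C-β (giving 2S); if the sense proves opposite, the pseudoenantiomeric epi-quinine thiourea is used with nothing else changed.

## Route

Step 1
Reactants: 1 2,4-dihydroxyacetophenone; 2 prenyl bromide (1-bromo-3-methylbut-2-ene)
Product: 3 1-[2,4-dihydroxy-3-(3-methylbut-2-en-1-yl)phenyl]ethan-1-one
Conditions: KOH (10% aq), 0 °C → rt, 16 h; chromatography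
Reagents that add atoms: none
Why: C-prenylation of a resorcinolate in water (phenoxide C-alkylation), where hydrogen-bonded oxygens steer the allylic bromide to carbon and C3, flanked by both oxygens, reacts preferentially (about 30–45% expected; 5-C- and 4-O-prenyl isomers are separated).

Step 2
Reactants: 4 4-hydroxybenzaldehyde; 5 3-chloro-3-methylbut-1-yne
Product: 6 4-[(2-methylbut-3-yn-2-yl)oxy]benzaldehyde
Conditions: K2CO3, KI (cat.), CuI (cat.), acetone, 60 °C
Reagents that add atoms: none
Why: Copper-assisted O-propargylation (Williamson-type etherification through a copper acetylide/allenylidene) forms the tertiary aryl propargyl ether at the only acidic OH, and the aldehyde is untouched.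

Step 3
Reactants: 3 1-[2,4-dihydroxy-3-(3-methylbut-2-en-1-yl)phenyl]ethan-1-one; 6 4-[(2-methylbut-3-yn-2-yl)oxy]benzaldehyde
Product: 8 (E)-1-[2,4-dihydroxy-3-(3-methylbut-2-en-1-yl)phenyl]-3-{4-[(2-methylbut-3-yn-2-yl)oxy]phenyl}prop-2-en-1-one, via aldol adduct 7 (not isolated)
Conditions: KOH (50% aq), EtOH, 0 °C → rt, 48 h; then cold 1 M HCl to pH 5
Reagents that add atoms: none
Why: Claisen–Schmidt (crossed aldol) condensation of the ketone enolate with the non-enolisable aldehyde followed by E1cB dehydration gives the (E)-chalcone, which stays open as its phenolate in strong base; the prenyl group and the tertiary propargyl ether are base-stable.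

Step 4
Reactants: 8 (E)-1-[2,4-dihydroxy-3-(3-methylbut-2-en-1-yl)phenyl]-3-{4-[(2-methylbut-3-yn-2-yl)oxy]phenyl}prop-2-en-1-one
Product: 11 (2S)-2-(2,2-dimethyl-2H-chromen-6-yl)-7-hydroxy-8-(3-methylbut-2-en-1-yl)-2,3-dihydro-4H-chromen-4-one, via ortho-allenylphenol chalcone 9 (not isolated), via chromenyl chalcone 10 (not isolated)
Conditions: PhMe (0.05 M, degassed), sealed tube, 180 °C (μW), 1 h; then −20 °C, 9-amino(9-deoxy)epi-quinidine-derived 3,5-bis(trifluoromethyl)phenyl thiourea (10 mol%), −20 → 0 °C, 48 h; silica plug, chromatography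
Reagents that add atoms: none
Why: Proposed new method: in neutral toluene the aryl 1,1-dimethylpropargyl ether undergoes aromatic propargyl Claisen rearrangement, tautomerisation to 9, 1,5-H shift and oxa-6π electrocyclisation to close ring D (10) while the chelated 2'-OH enone is expected not to cyclise without a base; after cooling, the bifunctional amine-thiourea activates the 2'-OH through its quinuclidine and the enone carbonyl through the thiourea, so that 6-endo-trig oxa-Michael addition to the Si face of C-β closes ring C and sets (2S); the closest known reactions are the thermal conversion of aryl 1,1-dimethylpropargyl ethers into 2,2-dimethyl-2H-chromenes and the cinchona-thiourea-catalysed cyclisation of 2'-hydroxychalcones and their α-ester analogues to flavanones.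

## Compound list

1 | 2,4-dihydroxyacetophenone | CC(=O)c1ccc(O)cc1O | starting material
2 | prenyl bromide (1-bromo-3-methylbut-2-ene) | CC(C)=CCBr | starting material
3 | 1-[2,4-dihydroxy-3-(3-methylbut-2-en-1-yl)phenyl]ethan-1-one | CC(=O)c1ccc(O)c(CC=C(C)C)c1O | intermediate
4 | 4-hydroxybenzaldehyde | O=Cc1ccc(O)cc1 | starting material
5 | 3-chloro-3-methylbut-1-yne | CC(C)(Cl)C#C | starting material
6 | 4-[(2-methylbut-3-yn-2-yl)oxy]benzaldehyde | CC(C)(C#C)Oc1ccc(C=O)cc1 | intermediate
7 | aldol adduct, racemic 3-hydroxy-1-[2,4-dihydroxy-3-(3-methylbut-2-en-1-yl)phenyl]-3-{4-[(2-methylbut-3-yn-2-yl)oxy]phenyl}propan-1-one | CC(C)=CCc1c(O)ccc(C(=O)CC(O)c2ccc(OC(C)(C)C#C)cc2)c1O | intermediate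
8 | (E)-1-[2,4-dihydroxy-3-(3-methylbut-2-en-1-yl)phenyl]-3-{4-[(2-methylbut-3-yn-2-yl)oxy]phenyl}prop-2-en-1-one | CC(C)=CCc1c(O)ccc(C(=O)/C=C/c2ccc(OC(C)(C)C#C)cc2)c1O | intermediate
9 | ortho-allenylphenol chalcone, (E)-1-[2,4-dihydroxy-3-(3-methylbut-2-en-1-yl)phenyl]-3-[4-hydroxy-3-(3-methylbuta-1,2-dien-1-yl)phenyl]prop-2-en-1-one | CC(C)=CCc1c(O)ccc(C(=O)/C=C/c2ccc(O)c(C=C=C(C)C)c2)c1O | intermediate
10 | chromenyl chalcone, (E)-1-[2,4-dihydroxy-3-(3-methylbut-2-en-1-yl)phenyl]-3-(2,2-dimethyl-2H-chromen-6-yl)prop-2-en-1-one | CC(C)=CCc1c(O)ccc(C(=O)/C=C/c2ccc3c(c2)C=CC(C)(C)O3)c1O | intermediate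
11 | (2S)-2-(2,2-dimethyl-2H-chromen-6-yl)-7-hydroxy-8-(3-methylbut-2-en-1-yl)-2,3-dihydro-4H-chromen-4-one | CC(C)=CCc1c(O)ccc2c1O[C@H](c1ccc3c(c1)C=CC(C)(C)O3)CC2=O | target

## Step count and risks

Total step count: 4. Longest linear sequence: 3 (steps 1 → 3 → 4, or 2 → 3 → 4).

The three steps most likely to fail:

**Step 4 (one-pot double ring closure).** The risks are racemic background cyclisation during heating, and low selectivity or reversibility of the oxa-Michael addition on a chalcone that carries a free, acidic 4'-OH. The fallback moves control of C2 from asymmetric ring closure to kinetic resolution. It sets out from 8: heating in N,N-diethylaniline at 190 °C, then NaOAc in refluxing EtOH, closes both rings (through 9 and 10) without stereocontrol to the racemic flavanone F1. Rh-catalysed asymmetric transfer hydrogenation of F1 ([Cp*RhCl((R,R)-TsDPEN)] 1 mol%, HCO2H/Et3N, EtOAc, rt, stopped near 55% conversion) reduces the (2R)-ketone to the cis-(2R,4R)-flavan-4-ol F2. The (R,R) ligand is the one expected from the acetophenone model and is confirmed on small scale. The unreacted (2S)-flavanone is separated by chromatography, and the route is rejoined at 11. The ketone-selective Rh hydride leaves the prenyl and chromene alkenes alone.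

**Step 1 (direct C-prenylation).** The risks are low yield and C3/C5/O regioisomers. The fallback replaces intermolecular C-alkylation by an intramolecular sigmatropic delivery. It sets out from 1: the non-chelated 4-OH is alkylated with 5 (K2CO3, KI, CuI, acetone, 60 °C) to 1-{2-hydroxy-4-[(2-methylbut-3-yn-2-yl)oxy]phenyl}ethan-1-one F3. Lindlar semihydrogenation (H2, Pd/CaCO3–Pb, quinoline, EtOAc) gives the 1,1-dimethylallyl ether 1-{2-hydroxy-4-[(2-methylbut-3-en-2-yl)oxy]phenyl}ethan-1-one F4. Aromatic Claisen rearrangement (PhNEt2, 130 °C) transfers the allyl unit to C3, the position favoured by bond fixation in the hydrogen-bonded chelate, and the route is rejoined at 3.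

**Step 3 (Claisen–Schmidt on the unprotected dihydroxy ketone).** The risk is sluggish enolisation of the phenoxide dianion, with Cannizzaro loss of 6. The fallback introduces a protecting group so that only the chelated 2-OH remains free. It sets out from 3: MOMCl, K2CO3, acetone gives 1-[2-hydroxy-4-(methoxymethoxy)-3-(3-methylbut-2-en-1-yl)phenyl]ethan-1-one F5. Condensation with 6 (KOH, EtOH/H2O, rt) gives the MOM-protected chalcone (E)-1-[2-hydroxy-4-(methoxymethoxy)-3-(3-methylbut-2-en-1-yl)phenyl]-3-{4-[(2-methylbut-3-yn-2-yl)oxy]phenyl}prop-2-en-1-one F6. Brief acetal cleavage (3 M HCl, MeOH, rt, monitored so that the prenyl group and the propargyl ether are not touched) returns the route to 8.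

## Further compounds

F1 | step 4 | racemic 2-(2,2-dimethyl-2H-chromen-6-yl)-7-hydroxy-8-(3-methylbut-2-en-1-yl)-2,3-dihydro-4H-chromen-4-one | CC(C)=CCc1c(O)ccc2c1OC(c1ccc3c(c1)C=CC(C)(C)O3)CC2=O
F2 | step 4 | cis-(2R,4R)-2-(2,2-dimethyl-2H-chromen-6-yl)-8-(3-methylbut-2-en-1-yl)-3,4-dihydro-2H-chromene-4,7-diol | CC(C)=CCc1c(O)ccc2c1O[C@@H](c1ccc3c(c1)C=CC(C)(C)O3)C[C@H]2O
F3 | step 1 | 1-{2-hydroxy-4-[(2-methylbut-3-yn-2-yl)oxy]phenyl}ethan-1-one | CC(=O)c1ccc(OC(C)(C)C#C)cc1O
F4 | step 1 | 1-{2-hydroxy-4-[(2-methylbut-3-en-2-yl)oxy]phenyl}ethan-1-one | CC(=O)c1ccc(OC(C)(C)C=C)cc1O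
F5 | step 3 | 1-[2-hydroxy-4-(methoxymethoxy)-3-(3-methylbut-2-en-1-yl)phenyl]ethan-1-one | CC(=O)c1ccc(OCOC)c(CC=C(C)C)c1O
F6 | step 3 | (E)-1-[2-hydroxy-4-(methoxymethoxy)-3-(3-methylbut-2-en-1-yl)phenyl]-3-{4-[(2-methylbut-3-yn-2-yl)oxy]phenyl}prop-2-en-1-one | CC(C)=CCc1c(OCOC)ccc(C(=O)/C=C/c2ccc(OC(C)(C)C#C)cc2)c1O
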